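## Retrosynthetic overview

1. Petrosin A ⇒ twofold C1–C2 disconnection of both quinolizidin-2-ones (quinolizidine numbering): an acyl anion equivalent (Breslow intermediate of a β-amino aldehyde) adds across the macrocyclic C1=C olefin, closing the two piperidone rings last.
2. Bis-aldehyde ⇒ macrocyclic bis(2-alkenylpiperidine) + two molecules of methacrolein (aza-Michael brings C2, C3, C4 and the methyl group).
3. 16-membered diene ⇒ head-to-tail metathesis cyclodimerisation of racemic trans-2-vinyl-3-(hex-5-enyl)piperidine; heterochiral pairing gives the meso ring.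
4. Monomer ⇒ N-Boc-2-piperidinone: enolate alkylation (C9), then N-acyliminium vinylation (C9a, trans).
5. Ring order: piperidine (bought) → 16-membered carbocycle → two 4-piperidone rings.

**Assumption:** the target SMILES is the centrosymmetric meso isomer (unit A 1R,3R,9S,9aS; unit B 1S,3S,9R,9aR; quinolizidine labels C1–C4, C9, C9a used throughout), so it is achiral and racemic 2,3-trans building blocks suffice; in steps 5 to 7 the same reaction runs at both symmetry-related sites in one operation and singly reacted species are not listed separately.

## Route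

**Step 1**
Reactants: 1 tert-butyl 2-oxopiperidine-1-carboxylate; 2 6-bromohex-1-ene
Product: 3 rac-tert-butyl 3-(hex-5-en-1-yl)-2-oxopiperidine-1-carboxylate
Conditions: LiN(SiMe3)2 (1.1 equiv), THF, −78 °C; then 2 (1.3 equiv), DMPU, −78 → 0 °C
Reagents that add atoms: none
Why: Lithium enolate alkylation of the imide-like N-Boc lactam with a primary bromide installs the future C9 with its hexenyl chain as a racemate, which is all the meso target needs.

**Step 2**
Reactants: 3 rac-tert-butyl 3-(hex-5-en-1-yl)-2-oxopiperidine-1-carboxylate
Product: 5 tert-butyl 3-(hex-5-en-1-yl)-2-methoxypiperidine-1-carboxylate (racemic; both C2 epimers), via hemiaminal 4 (not isolated)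
Conditions: LiBHEt3 (1.1 equiv), THF, −78 °C; H2O quench; crude 4, MeOH, pyridinium p-toluenesulfonate (5 mol%), rt
Reagents that add atoms: methanol, CO
Why: Partial hydride reduction of the activated N-Boc lactam carbonyl stops at the hemiaminal at −78 °C, and acid-catalysed N,O-acetal exchange gives the stable methoxy aminal; the C2 configuration is irrelevant because this carbon is ionised in step 3.

**Step 3**
Reactants: 5 tert-butyl 3-(hex-5-en-1-yl)-2-methoxypiperidine-1-carboxylate; 6 vinylmagnesium bromide
Product: 7 rac-tert-butyl (2R,3S)-3-(hex-5-en-1-yl)-2-vinylpiperidine-1-carboxylate (2,3-trans)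
Conditions: 6 (3 equiv), CuBr·SMe2 (3 equiv), BF3·OEt2 (3 equiv), THF, −78 → −20 °C; chromatography to remove the minor cis isomer
Reagents that add atoms: none
Why: N-acyliminium alkylation with a vinylcopper–BF3 reagent, in which BF3 ionises the N,O-acetal and the bulky reagent attacks axially, anti to the C3 chain, to give the 2,3-trans (diaxial) carbamate that sets C9a relative to C9 (trans expected as the major isomer; the dr is not known for this substrate).

**Step 4**
Reactants: 7 rac-tert-butyl (2R,3S)-3-(hex-5-en-1-yl)-2-vinylpiperidine-1-carboxylate (two molecules)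
Product: 9 meso (E,E) head-to-tail cyclodimer (16-membered diene; each N-Boc-piperidine 2,3-trans; ring A 2S,3S; ring B 2R,3R), via open-chain head-to-tail dimer 8 (not isolated)
Conditions: second-generation Hoveyda–Grubbs catalyst RuCl2(H2IMes)(=CH-C6H4-2-OiPr) (10 mol%), 1,4-benzoquinone (20 mol%), toluene (5 mM), 60 °C, Ar sparge; chromatography to separate the meso from the C2-symmetric diastereomer
Reagents that add atoms: none
Why: Cross-metathesis then ring-closing metathesis, in which the unhindered hexenyl end couples with the hindered vinyl end (hindered vinyls do not homodimerise and the tail-to-tail dimer is reversible), while the carbamate's A(1,3) strain holds the two arms trans-diaxial and so blocks intramolecular 8-ring closure; heterochiral pairing of the racemate gives the meso ring statistically (about 1:1 with the C2-symmetric isomer, which can be returned to 7 by ethenolysis), the C2 descriptor changes from 7 only because the priority order changes, and olefin geometry is erased in step 7.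

**Step 5**
Reactants: 9 meso (E,E) head-to-tail cyclodimer (bis-Boc)
Product: 10 meso macrocyclic bis(secondary amine)
Conditions: CF3CO2H, CH2Cl2, 0 °C → rt; aq. K2CO3 work-up
Reagents that add atoms: none
Why: Acidolytic Boc cleavage frees both piperidine nitrogens without touching the disubstituted olefins or the C9/C9a stereocentres.

**Step 6**
Reactants: 10 meso macrocyclic bis(secondary amine); 11 methacrolein (two molecules)
Product: 12 meso macrocyclic bis(β-amino aldehyde) (N-CH2-CH(CH3)-CHO on each nitrogen; C3 epimer mixture)
Conditions: 11 (6 equiv, freshly distilled), MeCN, 0 °C → rt, 16 h; volatiles removed cold under vacuum; used crude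
Reagents that add atoms: none
Why: Twofold aza-Michael addition, one molecule of the enal per secondary amine, delivers C4, C3 (with its methyl) and the C2 aldehyde of each unit in one operation; C3 forms as a labile epimer mixture that is corrected in step 7.

**Step 7**
Reactants: 12 meso macrocyclic bis(β-amino aldehyde)
Product: 13 petrosin A
Conditions: 3-(2,4,6-trimethylphenyl)-5,6,7,8-tetrahydro-4H-cyclohepta[d]thiazol-3-ium perchlorate (40 mol%), DBU (1.0 equiv), 1,4-dioxane (0.02 M), 120 °C, sealed tube, 36 h
Reagents that add atoms: none
Why: Proposed new method: the carbene converts each aldehyde into a Breslow intermediate (acyl anion equivalent) whose C2 adds to C1 of the ring olefin through a six-membered, Conia-ene-like transition state while the enol proton goes to the neighbouring olefin carbon (which becomes the fifth chain methylene), the closest known reaction being the carbene-catalysed intramolecular hydroacylation of unactivated olefins (2-allyloxybenzaldehydes to chroman-4-ones); C1 arises by this syn addition and, with C3, is then equilibrated by DBU at the α-positions to the predicted more stable trans-fused quinolizidinone (equatorial C3 methyl, axial C1 chain that avoids the peri clash with the equatorial C9 chain), C9 and C9a being left untouched.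

## Compound list

1 | tert-butyl 2-oxopiperidine-1-carboxylate | O=C1CCCCN1C(=O)OC(C)(C)C | starting material
2 | 6-bromohex-1-ene | BrCCCCC=C | starting material
3 | rac-tert-butyl 3-(hex-5-en-1-yl)-2-oxopiperidine-1-carboxylate (S enantiomer drawn) | O=C1N(C(=O)OC(C)(C)C)CCC[C@@H]1CCCCC=C | intermediate
4 | tert-butyl 3-(hex-5-en-1-yl)-2-hydroxypiperidine-1-carboxylate (hemiaminal; racemic, both C2 epimers) | OC1N(C(=O)OC(C)(C)C)CCC[C@@H]1CCCCC=C | intermediate (not isolated)
5 | tert-butyl 3-(hex-5-en-1-yl)-2-methoxypiperidine-1-carboxylate (racemic, both C2 epimers) | COC1N(C(=O)OC(C)(C)C)CCC[C@@H]1CCCCC=C | intermediate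
6 | vinylmagnesium bromide | C=C[Mg]Br | starting material
7 | rac-tert-butyl (2R,3S)-3-(hex-5-en-1-yl)-2-vinylpiperidine-1-carboxylate (2,3-trans; 2R,3S enantiomer drawn) | C=C[C@H]1N(C(=O)OC(C)(C)C)CCC[C@@H]1CCCCC=C | intermediate
8 | open-chain head-to-tail cross-metathesis dimer (heterochiral; both rings 2,3-trans; E olefin; one vinyl and one hexenyl end left) | C=C[C@H]1N(C(=O)OC(C)(C)C)CCC[C@@H]1CCCC/C=C/[C@@H]1N(C(=O)OC(C)(C)C)CCC[C@H]1CCCCC=C | intermediate (not isolated)
9 | meso (E,E) head-to-tail cyclodimer: 16-membered diene in which C2 of each N-Boc-piperidine is joined through CH=CH-(CH2)4 to C3 of the other; both rings 2,3-trans; ring A 2S,3S, ring B 2R,3R | O=C(OC(C)(C)C)N1CCC[C@@H]2CCCC/C=C/[C@@H]3N(C(=O)OC(C)(C)C)CCC[C@H]3CCCC/C=C/[C@@H]12 | intermediate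
10 | meso macrocyclic bis(secondary amine) (9 without the Boc groups) | N1CCC[C@@H]2CCCC/C=C/[C@@H]3NCCC[C@H]3CCCC/C=C/[C@@H]12 | intermediate
11 | methacrolein (2-methylprop-2-enal) | CC(=C)C=O | starting material
12 | meso macrocyclic bis(β-amino aldehyde): 10 with a 2-methyl-3-oxopropyl group on each nitrogen (aldehyde α-carbons epimeric) | O=CC(C)CN1CCC[C@@H]2CCCC/C=C/[C@@H]3N(CC(C)C=O)CCC[C@H]3CCCC/C=C/[C@@H]12 | intermediate
13 | petrosin A (meso; unit A 1R,3R,9S,9aS, unit B 1S,3S,9R,9aR) | C[C@@H]1CN2CCC[C@@H]3CCCCC[C@@H]4C(=O)[C@@H](C)CN5CCC[C@@H](CCCCC[C@@H](C1=O)[C@H]32)[C@H]45 | target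

## Step count and risks

Total steps: 7. Longest linear sequence: 7 (1 → 13).

The three steps most likely to fail are steps 7, 4 and 6, in that order.

The first risk is step 7, the twofold carbene-catalysed hydroacylation. An aliphatic, enolisable β-amino aldehyde and a flexible tether lie outside the known scope, and retro-Michael loss of methacrolein or acyloin formation may win. The fallback sets out from 12 and returns at 13, replacing the polar acyl anion equivalent by a nucleophilic acyl radical. Both aldehydes are oxidised (NaClO2, NaH2PO4, 2-methylbut-2-ene, tBuOH/H2O) to the meso bis(β-amino acid) F1. PhSeSePh/PBu3 converts this into the bis(Se-phenyl selenoester) F2. Slow addition of Bu3SnH and 2,2'-azobis(2-methylpropionitrile) in benzene at 80 °C makes each acyl radical close onto C1 in a 6-exo-trig mode, and the chain radical is reduced by the stannane. A final DBU/MeOH equilibration of C1 and C3 gives 13.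

The second risk is step 4, the metathesis cyclodimerisation. The hindered allylic carbamate olefin may be too slow, oligomers may dominate, and the meso ring is at best half of the cyclodimer. The fallback sets out from 5 and returns at 9, closing the macrocycle by C9a–C1 bond formation instead of olefin formation. Cross-metathesis of 5 with vinylboronic acid pinacol ester (the same second-generation Hoveyda–Grubbs catalyst RuCl2(H2IMes)(=CH-C6H4-2-OiPr), CH2Cl2, 40 °C) gives the (E)-alkenyl pinacol boronate F3. KHF2 in MeOH/H2O gives the potassium (E)-alkenyltrifluoroborate F4. BF3·OEt2 at high dilution (CH2Cl2, 2 mM, −40 → 0 °C) ionises the N,O-acetal, and the alkenylboron end of a second molecule adds at its boron-bearing carbon, anti to the C3 chain, twice. This gives 9 with the E olefins and trans rings already in place; the C2-symmetric isomer is still removed by chromatography.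

The third risk is step 6, the aza-Michael addition to methacrolein. The hindered amine may add reversibly or form enamine-type products, and the β-amino aldehyde is labile. The fallback sets out from 10 and returns at 12. Conjugate addition to methyl methacrylate (MeOH, 60 °C) gives the stable meso bis(β-amino methyl ester) F5. iBu2AlH in toluene at −78 °C, with the β-amino group chelating aluminium to hold the tetrahedral intermediate, then gives 12 cold for immediate use in step 7.

## Further compounds

F1 | step 7 | meso macrocyclic bis(β-amino acid) (12 with both CHO groups oxidised to CO2H) | OC(=O)C(C)CN1CCC[C@@H]2CCCC/C=C/[C@@H]3N(CC(C)C(O)=O)CCC[C@H]3CCCC/C=C/[C@@H]12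
F2 | step 7 | meso macrocyclic bis(Se-phenyl selenoester) | O=C([Se]c5ccccc5)C(C)CN1CCC[C@@H]2CCCC/C=C/[C@@H]3N(CC(C)C(=O)[Se]c4ccccc4)CCC[C@H]3CCCC/C=C/[C@@H]12
F3 | step 4 | tert-butyl 2-methoxy-3-[(E)-6-(4,4,5,5-tetramethyl-1,3,2-dioxaborolan-2-yl)hex-5-en-1-yl]piperidine-1-carboxylate (racemic, both C2 epimers) | COC1N(C(=O)OC(C)(C)C)CCC[C@@H]1CCCC/C=C/B2OC(C)(C)C(C)(C)O2
F4 | step 4 | potassium (E)-[6-(1-Boc-2-methoxypiperidin-3-yl)hex-1-en-1-yl]trifluoroborate (racemic, both C2 epimers) | COC1N(C(=O)OC(C)(C)C)CCC[C@@H]1CCCC/C=C/[B-](F)(F)F.[K+]
F5 | step 6 | meso macrocyclic bis(β-amino methyl ester) (10 with a 3-methoxy-2-methyl-3-oxopropyl group on each nitrogen) | COC(=O)C(C)CN1CCC[C@@H]2CCCC/C=C/[C@@H]3N(CC(C)C(=O)OC)CCC[C@H]3CCCC/C=C/[C@@H]12
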